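The chromone is disconnected at C2–C3 of the pyranone ring (ring C), the bond between the former acetyl methyl carbon and the carbonyl carbon of a 3-arylpropanoyl unit. The route exploits the ortho relation, on ring A, of O1 on C8a and the acetyl group on C4a: the acyl unit is first placed on that oxygen and then passed to the acetyl enolate in one operation, which forms C2–C3 and frees the phenol that later closes O1–C2. The precursor is the 2-acetyl-4,5-dimethoxyphenyl ester of a 3-arylpropanoic acid whose 3'-hydroxyl is masked as a methoxymethyl ether, removed by the same acid that closes the ring.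

Key step: step 3

Remarks:
- The target has no stereocenter and none arises in the route.
- The 3'-oxygen is masked as an acetal because it should survive carbodiimide and amide base and leave in the ring-closing acid step; this avoids a separate deprotection and any hydrogenation next to the C2=C3 bond.
- Diketone 7 is written as the diketo form; keto–enol and ring–chain tautomers are expected and all should converge in step 4.
- Compounds 1, 2 and 5 are assumed to be purchasable; 2 is a regulated alkylating agent and is handled accordingly.

Step 1
Reactants: 1 3-(3-hydroxy-4-methoxyphenyl)propanoic acid; 2 chloromethyl methyl ether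
Product: 4 3-[4-methoxy-3-(methoxymethoxy)phenyl]propanoic acid, via methoxymethyl ester 3 (not isolated)
Conditions: MOMCl (2.5 equiv), K2CO3 (3 equiv), DMF, 0 °C→rt; then 2 M aq. NaOH, MeOH, rt; cold 1 M HCl to pH 4
Reagents that add atoms: chloromethyl methyl ether, COCCl; sodium hydroxide, [Na+].[OH-] (its oxygen becomes the carboxyl OH on acyl–oxygen cleavage of the ester)
Why: Williamson-type O-alkylation of both the phenoxide and the carboxylate by the reactive α-chloro ether, followed by saponification of the resulting methoxymethyl ester, an acylal-like activated ester that hydroxide cleaves at the acyl carbon while the aryl acetal ether is inert to base.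

Step 2
Reactants: 4 3-[4-methoxy-3-(methoxymethoxy)phenyl]propanoic acid; 5 1-(2-hydroxy-4,5-dimethoxyphenyl)ethanone
Product: 6 2-acetyl-4,5-dimethoxyphenyl 3-[4-methoxy-3-(methoxymethoxy)phenyl]propanoate
Conditions: DCC (1.2 equiv), DMAP (0.2 equiv), CH2Cl2, 0 °C→rt
Reagents that add atoms: none
Why: Steglich esterification, in which DMAP intercepts the O-acylisourea as an N-acylpyridinium ion reactive enough to acylate the hydrogen-bonded, weakly nucleophilic ortho-acetyl phenol under neutral conditions that leave the acetal and the methyl ketone untouched.

Step 3
Reactants: 6 2-acetyl-4,5-dimethoxyphenyl 3-[4-methoxy-3-(methoxymethoxy)phenyl]propanoate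
Product: 7 1-(2-hydroxy-4,5-dimethoxyphenyl)-5-[4-methoxy-3-(methoxymethoxy)phenyl]pentane-1,3-dione
Conditions: LiN(SiMe3)2 (3.0 equiv), THF, −78 °C→rt; AcOH quench at 0 °C
Reagents that add atoms: none
Why: Baker–Venkataraman rearrangement, an intramolecular Claisen condensation: the amide base deprotonates the acetyl methyl group, the lithium enolate adds to the ester carbonyl held ortho to it to give a six-membered tetrahedral alkoxide, and this collapses with expulsion of the ring A phenoxide, forming C2–C3. The closest known reaction type is the O-to-C acyl shift of 2-acyloxyacetophenones that carry enolisable aliphatic acyl groups, as used for 2-alkyl- and 2-phenethylchromones. No ring is retained, the cyclic adduct being only a transient formed by 6-exo-trig attack, and no stereocenter is created. The selectivity needed is ketone enolate over ester enolate, because the ester enolate could expel the aryloxide as a ketene or add to the ketone on the way to a 4-methylcoumarin; the higher acidity and easier access of the methyl ketone toward a hindered amide base at −78 °C should secure it. Three equivalents of base are used because the phenoxide and the diketone each consume one, and the resulting phenoxide–diketonate is the thermodynamic sink that drives the transfer and shields the product from retro-Claisen cleavage.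

Step 4
Reactants: 7 1-(2-hydroxy-4,5-dimethoxyphenyl)-5-[4-methoxy-3-(methoxymethoxy)phenyl]pentane-1,3-dione
Product: 9 2-[2-(3-hydroxy-4-methoxyphenyl)ethyl]-6,7-dimethoxy-4H-chromen-4-one, via methoxymethyl-protected chromone 8 (not isolated)
Conditions: HCl (ca. 1 M, from conc. HCl), MeOH, 60 °C
Reagents that add atoms: none
Why: Acid-catalysed cyclodehydration of a 1-(2-hydroxyaryl)-1,3-diketone, in which the ring A phenol adds to the activated side-chain carbonyl and loss of water closes O1–C2 to the stable 4-pyranone, while the same acid cleaves the methoxymethyl acetal by methanolysis with the formaldehyde unit trapped as dimethoxymethane; the order of the two events is immaterial because both paths converge on 9.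

Compound list
1 | 3-(3-hydroxy-4-methoxyphenyl)propanoic acid | COc1ccc(CCC(=O)O)cc1O | starting material
2 | chloromethyl methyl ether | COCCl | starting material
3 | methoxymethyl 3-[4-methoxy-3-(methoxymethoxy)phenyl]propanoate | COCOC(=O)CCc1ccc(OC)c(OCOC)c1 | intermediate (not isolated)
4 | 3-[4-methoxy-3-(methoxymethoxy)phenyl]propanoic acid | COCOc1cc(CCC(=O)O)ccc1OC | intermediate
5 | 1-(2-hydroxy-4,5-dimethoxyphenyl)ethanone (2-hydroxy-4,5-dimethoxyacetophenone) | CC(=O)c1cc(OC)c(OC)cc1O | starting material
6 | 2-acetyl-4,5-dimethoxyphenyl 3-[4-methoxy-3-(methoxymethoxy)phenyl]propanoate | CC(=O)c1cc(OC)c(OC)cc1OC(=O)CCc1ccc(OC)c(OCOC)c1 | intermediate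
7 | 1-(2-hydroxy-4,5-dimethoxyphenyl)-5-[4-methoxy-3-(methoxymethoxy)phenyl]pentane-1,3-dione | COCOc1cc(CCC(=O)CC(=O)c2cc(OC)c(OC)cc2O)ccc1OC | intermediate
8 | 6,7-dimethoxy-2-{2-[4-methoxy-3-(methoxymethoxy)phenyl]ethyl}-4H-chromen-4-one | COCOc1cc(CCc2cc(=O)c3cc(OC)c(OC)cc3o2)ccc1OC | intermediate (not isolated)
9 | 2-[2-(3-hydroxy-4-methoxyphenyl)ethyl]-6,7-dimethoxy-4H-chromen-4-one | COc1ccc(CCc2cc(=O)c3cc(OC)c(OC)cc3o2)cc1O | target

Total step count: 4. Longest linear sequence: 4 steps (1 → 4 → 6 → 7 → 9).

Steps most likely to fail

Step 3. The base may enolise the ester side instead, which would lead to loss of the aryloxide through a ketene or to aldol closure toward a coumarin; the acyl transfer may also stall. The fallback sets out from 4 and 5 and returns at 7, making the same C2–C3 bond intermolecularly. Acid 4 is treated with 1,1'-carbonyldiimidazole in THF to give the acyl imidazole 1-(1H-imidazol-1-yl)-3-[4-methoxy-3-(methoxymethoxy)phenyl]propan-1-one F1. Ketone 5 is converted separately with LiN(SiMe3)2 (3 equiv, THF, −78 °C) into its dilithium phenoxide–enolate, and F1 is added to it. Crossed Claisen C-acylation of the preformed ketone enolate, with no aryl ester present to enolise, should give 7 after an AcOH quench.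

Step 2. Acylation of the hydrogen-bonded phenol may be slow enough that the activated acid is lost by O-to-N acyl shift in the carbodiimide adduct. The fallback sets out from 4 and returns at 6, using a discrete acyl chloride and a preformed phenoxide. Acid 4 is converted with 1-chloro-N,N,2-trimethylprop-1-en-1-amine in CH2Cl2, which releases no HCl and so spares the acetal, into 3-[4-methoxy-3-(methoxymethoxy)phenyl]propanoyl chloride F2. This is added to the sodium phenoxide of 5 (NaH, THF, 0 °C) to give 6 by direct O-acylation.

Step 4. The methoxymethyl cation released in acid may be captured by the electron-rich rings, or methanol may cleave the diketone before the ring closes. The fallback sets out from 7 and returns at 9, separating the two events; it makes no compound outside the list (F0). Diketone 7 is cyclodehydrated under buffered conditions (NaOAc, AcOH, 100 °C) that should leave the acetal in place, and chromone 8 is isolated. The acetal is then cleaved on the stable chromone with ZnBr2 and 1-propanethiol in CH2Cl2 at rt, where the thiol traps the methoxymethyl unit, to give 9.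

Further compounds
F1 | step 3 | 1-(1H-imidazol-1-yl)-3-[4-methoxy-3-(methoxymethoxy)phenyl]propan-1-one | COCOc1cc(CCC(=O)n2ccnc2)ccc1OC
F2 | step 2 | 3-[4-methoxy-3-(methoxymethoxy)phenyl]propanoyl chloride | COCOc1cc(CCC(=O)Cl)ccc1OC
F0 | step 4 | none | none
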